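**Retrosynthetic overview**
- The target comes from its 7,2'-bis(MOM) ether by mild acetal cleavage (last step, no ring formed).
- Both C5 units are disconnected together: the C8–CH2 bond (linear prenyl) and the C5'–CMe2 bond (reverse prenyl) come from a 5,4'-bis(O-prenyl) flavone by one new double Claisen cascade (Claisen–Cope on ring A, ortho-Claisen on ring B).
- The bis(prenyl ether) comes from the 5,4'-diol, which comes from a 5,4'-dibenzyl-7,2'-bis(MOM) flavone (hydrogenolysis, then double O-prenylation).
- Ring C (the pyran-4-one, the only ring built) comes from a 2'-hydroxychalcone by oxa-Michael closure then dehydrogenation; the chalcone comes from a Claisen–Schmidt union of the ring-A acetophenone and the ring-B aldehyde.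
- Rings A and B are bought intact: 2,4,6-trihydroxyacetophenone and 4-(benzyloxy)-2-hydroxybenzaldehyde.

Assumption: the target SMILES has no stereocentre and no stereogenic double bond, so "single enantiomer" is taken to mean the one achiral compound shown.

**Route**

Step 1
Reactants: 1 2,4,6-trihydroxyacetophenone
Product: 2 1-[2,6-dihydroxy-4-(methoxymethoxy)phenyl]ethan-1-one
Conditions: MOMCl (1.05 equiv), i-Pr2NEt, CH2Cl2/THF, 0 °C
Reagents that add atoms: MOMCl (chloromethyl methyl ether), COCCl
Why: The 4-OH is the only hydroxyl not hydrogen-bonded to the acetyl group and is the most acidic, so one equivalent of the α-chloro ether alkylates it selectively (Williamson-type O-alkylation, MOM protection).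

Step 2
Reactants: 2 1-[2,6-dihydroxy-4-(methoxymethoxy)phenyl]ethan-1-one
Product: 3 1-[2-(benzyloxy)-6-hydroxy-4-(methoxymethoxy)phenyl]ethan-1-one
Conditions: BnBr (1.0 equiv), K2CO3, acetone, reflux
Reagents that add atoms: benzyl bromide, BrCc1ccccc1
Why: Williamson mono-benzylation of the symmetric 2,6-diol stops after one alkylation because the remaining hydroxyl is locked in a strong chelate with the ketone and reacts much more slowly.

Step 3
Reactants: 4 4-(benzyloxy)-2-hydroxybenzaldehyde
Product: 5 4-(benzyloxy)-2-(methoxymethoxy)benzaldehyde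
Conditions: MOMCl, i-Pr2NEt, CH2Cl2, 0 °C to rt
Reagents that add atoms: MOMCl (chloromethyl methyl ether), COCCl
Why: Williamson-type MOM protection of the salicylaldehyde hydroxyl masks the future 2'-OH with a group that survives base, hydrogenolysis and heat.

Step 4
Reactants: 3 1-[2-(benzyloxy)-6-hydroxy-4-(methoxymethoxy)phenyl]ethan-1-one; 5 4-(benzyloxy)-2-(methoxymethoxy)benzaldehyde
Product: 6 (E)-1-[2-(benzyloxy)-6-hydroxy-4-(methoxymethoxy)phenyl]-3-[4-(benzyloxy)-2-(methoxymethoxy)phenyl]prop-2-en-1-one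
Conditions: KOH, EtOH/H2O, rt
Reagents that add atoms: none
Why: Claisen–Schmidt (crossed aldol) condensation of the methyl ketone enolate with the non-enolisable aldehyde, followed by E1cB dehydration, gives the thermodynamically favoured E-enone and leaves the chelated phenol free for ring closure.

Step 5
Reactants: 6 (E)-1-[2-(benzyloxy)-6-hydroxy-4-(methoxymethoxy)phenyl]-3-[4-(benzyloxy)-2-(methoxymethoxy)phenyl]prop-2-en-1-one
Product: 8 5-(benzyloxy)-2-[4-(benzyloxy)-2-(methoxymethoxy)phenyl]-7-(methoxymethoxy)-4H-chromen-4-one, via racemic flavanone 7 (not isolated)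
Conditions: NaOAc, EtOH, reflux; then I2 (1.2 equiv), pyridine, 95 °C
Reagents that add atoms: none
Why: Acetate-catalysed 6-endo oxa-Michael closure gives the racemic flavanone, whose C3 enol is iodinated and loses HI to pyridine (α-iodination/E2 dehydrogenation), so the transient C2 stereocentre is erased and no acid is present to attack the MOM groups.

Step 6
Reactants: 8 5-(benzyloxy)-2-[4-(benzyloxy)-2-(methoxymethoxy)phenyl]-7-(methoxymethoxy)-4H-chromen-4-one
Product: 9 5-hydroxy-2-[4-hydroxy-2-(methoxymethoxy)phenyl]-7-(methoxymethoxy)-4H-chromen-4-one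
Conditions: H2 (1 atm), 10% Pd/C, EtOAc/THF, rt
Reagents that add atoms: none
Why: Catalytic hydrogenolysis of the two aryl benzyl ethers is much faster than reduction of the vinylogous-ester C2=C3 bond and leaves the MOM acetals intact, freeing exactly the two oxygens to be prenylated.

Step 7
Reactants: 9 5-hydroxy-2-[4-hydroxy-2-(methoxymethoxy)phenyl]-7-(methoxymethoxy)-4H-chromen-4-one
Product: 10 7-(methoxymethoxy)-2-{2-(methoxymethoxy)-4-[(3-methylbut-2-en-1-yl)oxy]phenyl}-5-[(3-methylbut-2-en-1-yl)oxy]-4H-chromen-4-one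
Conditions: prenyl bromide (3 equiv), Cs2CO3, DMF, 50 °C
Reagents that add atoms: prenyl bromide (1-bromo-3-methylbut-2-ene), CC(C)=CCBr
Why: Williamson O-alkylation in a dipolar aprotic solvent etherifies the free 4'-phenoxide at once and the chelated 5-OH on warming with caesium carbonate, O-alkylation being favoured over C-alkylation under these conditions.

Step 8
Reactants: 10 7-(methoxymethoxy)-2-{2-(methoxymethoxy)-4-[(3-methylbut-2-en-1-yl)oxy]phenyl}-5-[(3-methylbut-2-en-1-yl)oxy]-4H-chromen-4-one
Product: 12 5-hydroxy-2-[4-hydroxy-2-(methoxymethoxy)-5-(2-methylbut-3-en-2-yl)phenyl]-7-(methoxymethoxy)-8-(3-methylbut-2-en-1-yl)-4H-chromen-4-one, via ring-A-rearranged mono-ether 11 (not isolated)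
Conditions: Eu(fod)3 (10 mol %), NaHCO3, 1,2-dichlorobenzene, 85 °C; then 170 °C (Ar)
Reagents that add atoms: none
Why: Proposed new method: a one-flask, temperature-gated, site-divergent double aromatic Claisen cascade that turns two identical O-prenyl ethers into two different C5 units; at 85 °C Eu(III) chelates the C4 carbonyl and O5 and triggers a [3,3] shift of the 5-O-prenyl group to C6, and because C8 (para to O5) is free a second [3,3] (Cope) shift carries the group on to C8 as a linear prenyl before tautomerisation to the chelated 5-OH; at 170 °C the unchelated 4'-O-prenyl ether undergoes a concerted ortho-Claisen shift to C5' (para to the 2'-OMOM donor and unhindered, whereas C3' lies between two oxygens), and since its para carbon C1' is blocked there is no Cope exit, so tautomerisation fixes the inverted 1,1-dimethylallyl group next to the new 4'-OH; the closest known reactions are the Eu(fod)3-catalysed para-Claisen–Cope rearrangement of 5-prenyloxyflavonoids and the thermal ortho-Claisen rearrangement of 4-prenyloxy-2-alkoxyaryl enones, which to my knowledge have not been run together on one substrate in one operation; no stereocentre is formed.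

Step 9
Reactants: 12 5-hydroxy-2-[4-hydroxy-2-(methoxymethoxy)-5-(2-methylbut-3-en-2-yl)phenyl]-7-(methoxymethoxy)-8-(3-methylbut-2-en-1-yl)-4H-chromen-4-one
Product: 13 5,7-dihydroxy-2-[2,4-dihydroxy-5-(2-methylbut-3-en-2-yl)phenyl]-8-(3-methylbut-2-en-1-yl)-4H-chromen-4-one
Conditions: aq. 3 M HCl/MeOH (1:5), 40 °C
Reagents that add atoms: none
Why: Acid-catalysed acetal exchange removes both MOM groups as dimethoxymethane under conditions mild enough that the ortho-prenyl and ortho-(1,1-dimethylallyl) phenols do not cyclise to chroman or dihydrobenzofuran (MOM deprotection).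

**Compound list**
1 | 2,4,6-trihydroxyacetophenone | CC(=O)c1c(O)cc(O)cc1O | starting material
2 | 1-[2,6-dihydroxy-4-(methoxymethoxy)phenyl]ethan-1-one | CC(=O)c1c(O)cc(OCOC)cc1O | intermediate
3 | 1-[2-(benzyloxy)-6-hydroxy-4-(methoxymethoxy)phenyl]ethan-1-one | CC(=O)c1c(O)cc(OCOC)cc1OCc2ccccc2 | intermediate
4 | 4-(benzyloxy)-2-hydroxybenzaldehyde | O=Cc1ccc(OCc2ccccc2)cc1O | starting material
5 | 4-(benzyloxy)-2-(methoxymethoxy)benzaldehyde | O=Cc1ccc(OCc2ccccc2)cc1OCOC | intermediate
6 | (E)-1-[2-(benzyloxy)-6-hydroxy-4-(methoxymethoxy)phenyl]-3-[4-(benzyloxy)-2-(methoxymethoxy)phenyl]prop-2-en-1-one (E-chalcone) | COCOc1cc(O)c(C(=O)/C=C/c2ccc(OCc3ccccc3)cc2OCOC)c(OCc2ccccc2)c1 | intermediate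
7 | rac-5-(benzyloxy)-2-[4-(benzyloxy)-2-(methoxymethoxy)phenyl]-7-(methoxymethoxy)chroman-4-one (racemic flavanone, not isolated) | COCOc1cc(OCc2ccccc2)c2c(c1)OC(c1ccc(OCc3ccccc3)cc1OCOC)CC2=O | intermediate
8 | 5-(benzyloxy)-2-[4-(benzyloxy)-2-(methoxymethoxy)phenyl]-7-(methoxymethoxy)-4H-chromen-4-one | COCOc1cc(OCc2ccccc2)c2c(c1)oc(-c1ccc(OCc3ccccc3)cc1OCOC)cc2=O | intermediate
9 | 5-hydroxy-2-[4-hydroxy-2-(methoxymethoxy)phenyl]-7-(methoxymethoxy)-4H-chromen-4-one | COCOc1cc(O)c2c(c1)oc(-c1ccc(O)cc1OCOC)cc2=O | intermediate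
10 | 7-(methoxymethoxy)-2-{2-(methoxymethoxy)-4-[(3-methylbut-2-en-1-yl)oxy]phenyl}-5-[(3-methylbut-2-en-1-yl)oxy]-4H-chromen-4-one | COCOc1cc(OCC=C(C)C)c2c(c1)oc(-c1ccc(OCC=C(C)C)cc1OCOC)cc2=O | intermediate
11 | 5-hydroxy-7-(methoxymethoxy)-2-{2-(methoxymethoxy)-4-[(3-methylbut-2-en-1-yl)oxy]phenyl}-8-(3-methylbut-2-en-1-yl)-4H-chromen-4-one (ring-A-rearranged mono-ether, not isolated) | COCOc1cc(O)c2c(c1CC=C(C)C)oc(-c1ccc(OCC=C(C)C)cc1OCOC)cc2=O | intermediate
12 | 5-hydroxy-2-[4-hydroxy-2-(methoxymethoxy)-5-(2-methylbut-3-en-2-yl)phenyl]-7-(methoxymethoxy)-8-(3-methylbut-2-en-1-yl)-4H-chromen-4-one | COCOc1cc(O)c2c(c1CC=C(C)C)oc(-c1cc(C(C)(C)C=C)c(O)cc1OCOC)cc2=O | intermediate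
13 | 5,7-dihydroxy-2-[2,4-dihydroxy-5-(2-methylbut-3-en-2-yl)phenyl]-8-(3-methylbut-2-en-1-yl)-4H-chromen-4-one (CNP0315714.0, achiral) | C=CC(C)(C)c1cc(-c2cc(=O)c3c(O)cc(O)c(CC=C(C)C)c3o2)c(O)cc1O | target

**Step count and risks**

Total steps: 9. Longest linear sequence: 8 steps (1 → 2 → 3 → 6 → 8 → 9 → 10 → 12 → 13; the aldehyde branch 4 → 5 joins at step 4).

Three steps most likely to fail:

Step 5 (oxa-Michael closure, then I2/pyridine dehydrogenation). The electron-rich rings may be iodinated, or the dehydrogenation may stall at the flavanone. The fallback sets out from 6 and comes back at 8. Chalcone 6 is closed with NaOAc/EtOH and the flavanone 7 is isolated. It is then dehydrogenated by palladium catalysis (Pd(TFA)2 10 mol %, DMSO, O2 1 atm, 80 °C), which goes through a Pd enolate and β-hydride elimination instead of halogenation/elimination and therefore cannot halogenate the rings. This detour makes no compound outside the list (F0).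

Step 7 (double O-prenylation). The carbonyl-chelated 5-OH may resist alkylation, or the phenoxide may C-prenylate. The fallback sets out from 9 and comes back at 10. Both phenols are etherified by Mitsunobu reaction with 3-methylbut-2-en-1-ol, PPh3 and DIAD in THF (0 °C to rt). This activates the alcohol instead of the phenoxide, runs at neutral pH, is known to work on chelated phenols and cannot C-alkylate. This detour makes no compound outside the list (F0).

Step 8 (proposed new double Claisen cascade). The ring-A shift may stop at C6 (6-(1,1-dimethylallyl) isomer). The hotter ring-B stage may cause deprenylation or abnormal Claisen isomerisation of the new ortho-(1,1-dimethylallyl) phenol. The fallback uses only known reaction types, sets out from 9 and comes back at 13. It runs the two rearrangements one at a time, ring B first, on substrates that each carry a single prenyl ether.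
- Diol 9 is alkylated only at the free 4'-OH (prenyl bromide 1.1 equiv, K2CO3, acetone, rt; the chelated 5-OH does not react) to give the 4'-O-prenyl ether F1.
- Thermal ortho-Claisen rearrangement (EtOH/H2O 4:1, 130 °C, sealed tube) moves that group to C5' and gives the 5'-(1,1-dimethylallyl) 5,4'-diol F2.
- The new hindered 4'-OH is capped with MOMCl/i-Pr2NEt to give the tris-MOM ether F3.
- The chelated 5-OH is prenylated (prenyl bromide, Cs2CO3, DMF, 50 °C) to give the 5-O-prenyl ether F4.
- Eu(fod)3/NaHCO3 in chlorobenzene at 85 °C effects the known para-Claisen–Cope shift to give the 8-prenyl tris-MOM ether F5.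
- Aqueous HCl/MeOH at 40 °C removes the three MOM groups to give target 13.

**Further compounds**
F0 | step 5 | none | none
F0 | step 7 | none | none
F1 | step 8 | 5-hydroxy-7-(methoxymethoxy)-2-{2-(methoxymethoxy)-4-[(3-methylbut-2-en-1-yl)oxy]phenyl}-4H-chromen-4-one | COCOc1cc(O)c2c(c1)oc(-c1ccc(OCC=C(C)C)cc1OCOC)cc2=O
F2 | step 8 | 5-hydroxy-2-[4-hydroxy-2-(methoxymethoxy)-5-(2-methylbut-3-en-2-yl)phenyl]-7-(methoxymethoxy)-4H-chromen-4-one | COCOc1cc(O)c2c(c1)oc(-c1cc(C(C)(C)C=C)c(O)cc1OCOC)cc2=O
F3 | step 8 | 2-[2,4-bis(methoxymethoxy)-5-(2-methylbut-3-en-2-yl)phenyl]-5-hydroxy-7-(methoxymethoxy)-4H-chromen-4-one | COCOc1cc(O)c2c(c1)oc(-c1cc(C(C)(C)C=C)c(OCOC)cc1OCOC)cc2=O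
F4 | step 8 | 2-[2,4-bis(methoxymethoxy)-5-(2-methylbut-3-en-2-yl)phenyl]-7-(methoxymethoxy)-5-[(3-methylbut-2-en-1-yl)oxy]-4H-chromen-4-one | COCOc1cc(OCC=C(C)C)c2c(c1)oc(-c1cc(C(C)(C)C=C)c(OCOC)cc1OCOC)cc2=O
F5 | step 8 | 2-[2,4-bis(methoxymethoxy)-5-(2-methylbut-3-en-2-yl)phenyl]-5-hydroxy-7-(methoxymethoxy)-8-(3-methylbut-2-en-1-yl)-4H-chromen-4-one | COCOc1cc(O)c2c(c1CC=C(C)C)oc(-c1cc(C(C)(C)C=C)c(OCOC)cc1OCOC)cc2=O
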